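Ring atoms are numbered C1 (bears the chain C1', C2'), C2, C3 (free carbinol), C4, C5 (methoxy carbon) and C6 (acetoxy carbon). The route rests on opening the C4=C5 bond: the C5 methyl enol ether beside the C6 carbinol is read as an olefinated methyl α-silyloxy ester. In one operation a titanium alkylidene raised at C4 from a vinyl group olefinates the ester carbonyl C5, closing the cyclohexa-1,4-diene ring and creating the enol ether. The precursor is an acyclic methyl hepta-3,6-dienoate with all three stereocentres in place, whose Z-configured C1=C2 alkene holds C3 and C6, and hence C4 and C5, on the same side.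

Key step: step 10

Remark: the reduced titanium reagent is drawn formally as Cl2Ti=CHCH3 and its substrate-bound successor 19 as the matching dichlorotitanium alkylidene. Acyclic compounds carry chain numbers and ring compounds the ring numbers above; the C3 descriptor changes from S to R on ring closure through priority rules only.

Step 1
Reactants: 1 (R)-epichlorohydrin; 2 dodecylmagnesium bromide C12H25MgBr
Product: 4 (2R)-2-tridecyloxirane, via (2R)-1-chloropentadecan-2-ol 3 (not isolated)
Conditions: CuI (10 mol %), THF, −40 to 0 °C; NH4Cl (aq); then NaOH (powder), Et2O, rt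
Reagents that add atoms: none
Why: Copper-catalysed Grignard opening (SN2) at the unsubstituted epoxide carbon and Williamson closure of the chlorohydrin give the homologated epoxide; neither event touches the stereocentre, so C2' comes from the chiral pool as (R).

Step 2
Reactants: 4 (2R)-2-tridecyloxirane; 5 lithium acetylide–ethylenediamine complex LiC≡CH·H2NCH2CH2NH2
Product: 6 (4R)-heptadec-1-yn-4-ol
Conditions: DMSO, 0 °C to rt; NH4Cl (aq)
Reagents that add atoms: none
Why: Acetylide alkylation by SN2 opening of the terminal epoxide at its CH2 carbon leaves the carbinol stereocentre untouched.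

Step 3
Reactants: 6 (4R)-heptadec-1-yn-4-ol
Product: 7 (4R)-4-(triethylsilyloxy)heptadec-1-yne
Conditions: TESCl, imidazole, CH2Cl2, 0 °C to rt
Reagents that add atoms: chlorotriethylsilane, CC[Si](Cl)(CC)CC
Why: Imidazole-promoted silylation of a secondary alcohol masks O2' with the group that is later removed together with the O6 silyl ether.

Step 4
Reactants: 7 (4R)-4-(triethylsilyloxy)heptadec-1-yne; 8 acrolein
Product: 10 (3S,7R)-7-(triethylsilyloxy)icos-1-en-4-yn-3-ol, via ethyl(alkynyl)zinc 9 (not isolated)
Conditions: Et2Zn, Cy2NH (5 mol %), Et2O, rt; then (R)-BINOL (40 mol %), Ti(OiPr)4 (50 mol %), 8 (excess), 0 °C; NH4Cl (aq)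
Reagents that add atoms: none
Why: Catalytic asymmetric alkynylzinc addition to an aldehyde (BINOL–Ti(OiPr)4 type, established for enals) sets C3 under ligand control; the (R)-BINOL complex is expected to deliver the alkynyl group to the Re face of acrolein, which corresponds to the (3S) carbinol, and the remote C7 centre has no say.

Step 5
Reactants: 10 (3S,7R)-7-(triethylsilyloxy)icos-1-en-4-yn-3-ol
Product: 12 (3S,4Z,7R)-5-iodo-7-(triethylsilyloxy)icosa-1,4-dien-3-ol, via cyclic vinylalanate 11 (not isolated)
Conditions: NaAlH2(OCH2CH2OMe)2, THF, 0 °C; EtOAc; then I2, THF, −78 to 0 °C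
Reagents that add atoms: iodine, II
Why: Hydroxyl-directed trans-hydroalumination of the propargylic alcohol places aluminium on the alkyne carbon distal to the alkoxide in a five-membered oxaaluminacycle, with hydride adding anti; iodinolysis with retention then gives the Z iodoalkene with iodine cis to the carbinol carbon.

Step 6
Reactants: 12 (3S,4Z,7R)-5-iodo-7-(triethylsilyloxy)icosa-1,4-dien-3-ol
Product: 13 (3S,4Z,7R)-3-(tert-butyldimethylsilyloxy)-5-iodo-7-(triethylsilyloxy)icosa-1,4-diene
Conditions: TBSCl, imidazole, DMF, rt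
Reagents that add atoms: tert-butyldimethylsilyl chloride, CC(C)(C)[Si](C)(C)Cl
Why: Imidazole-promoted silylation of the allylic alcohol installs at O3 the silyl ether that should outlast the later cleavage of the two triethylsilyl ethers.

Step 7
Reactants: 13 (3S,4Z,7R)-3-(tert-butyldimethylsilyloxy)-5-iodo-7-(triethylsilyloxy)icosa-1,4-diene; 14 dimethyl oxalate
Product: 16 methyl (3Z,5S)-5-(tert-butyldimethylsilyloxy)-2-oxo-3-[(2R)-2-(triethylsilyloxy)pentadecyl]hepta-3,6-dienoate, via alkenylmagnesium chloride 15 (not isolated)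
Conditions: i-PrMgCl·LiCl, THF, 0 °C to rt; then cannulated into 14 (3 equiv), THF, −78 °C; NH4Cl (aq)
Reagents that add atoms: none
Why: Iodine–magnesium exchange retains the alkene geometry and the alkenyl Grignard monoacylates excess dimethyl oxalate at low temperature (standard α-keto ester synthesis); magnesium is chosen over lithium because two silyloxy groups sit 1,4 to the carbanion carbon and a lithium species could undergo oxygen-to-carbon silyl migration (retro-Brook).

Step 8
Reactants: 16 methyl (3Z,5S)-5-(tert-butyldimethylsilyloxy)-2-oxo-3-[(2R)-2-(triethylsilyloxy)pentadecyl]hepta-3,6-dienoate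
Product: 17 methyl (2S,3Z,5S)-5-(tert-butyldimethylsilyloxy)-2-hydroxy-3-[(2R)-2-(triethylsilyloxy)pentadecyl]hepta-3,6-dienoate
Conditions: 2-methyl-CBS-oxazaborolidine (0.5 equiv, the enantiomer that delivers the (2S) product), catecholborane, toluene, −78 °C
Reagents that add atoms: none
Why: Corey–Bakshi–Shibata reduction sets C6 under catalyst control: with the branched alkenyl residue as the large group and the planar ester as the small one, the catalyst of the appropriate hand is expected to deliver hydride to the face that gives the (2S) alcohol, and catecholborane at −78 °C should reduce only the ketone.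

Step 9
Reactants: 17 methyl (2S,3Z,5S)-5-(tert-butyldimethylsilyloxy)-2-hydroxy-3-[(2R)-2-(triethylsilyloxy)pentadecyl]hepta-3,6-dienoate
Product: 18 methyl (2S,3Z,5S)-5-(tert-butyldimethylsilyloxy)-2-(triethylsilyloxy)-3-[(2R)-2-(triethylsilyloxy)pentadecyl]hepta-3,6-dienoate
Conditions: TESOTf, 2,6-lutidine, CH2Cl2, −78 °C
Reagents that add atoms: triethylsilyl trifluoromethanesulfonate, CC[Si](CC)(CC)OS(=O)(=O)C(F)(F)F
Why: Silyl triflate silylation of the hindered α-hydroxy ester with a non-nucleophilic base at low temperature should not epimerise the ester α-centre C6.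

Step 10
Reactants: 18 methyl (2S,3Z,5S)-5-(tert-butyldimethylsilyloxy)-2-(triethylsilyloxy)-3-[(2R)-2-(triethylsilyloxy)pentadecyl]hepta-3,6-dienoate
Product: 20 (3R,6S)-3-(tert-butyldimethylsilyloxy)-5-methoxy-6-(triethylsilyloxy)-1-[(2R)-2-(triethylsilyloxy)pentadecyl]cyclohexa-1,4-diene, via titanium alkylidene 19 (not isolated)
Conditions: TiCl4, TMEDA, THF–CH2Cl2, 0 °C; Zn, PbCl2 (cat.), rt; then 18, CH3CHBr2, rt to 65 °C; K2CO3 (aq), Et3N
Reagents that add atoms: none
Why: The titanium ethylidene made from CH3CHBr2, Zn and TiCl4–TMEDA (Takai–Utimoto reagent) should exchange with the terminal vinyl group by [2+2] addition and cycloreversion, releasing propene and leaving titanium on C4 (19); [2+2] addition of this alkylidene to the ester carbonyl C5 and collapse of the oxatitanacyclobutane then expel a titanium oxo species and form the C4=C5 enol ether. The closest known reaction type is the titanium-alkylidene cyclisation of olefinic esters to cyclic enol ethers (tandem olefin metathesis–carbonyl olefination); here the alkene lies in the acyl branch, so a carbocycle with an exocyclic methoxy group results, as in intramolecular titanium-alkylidene olefinations of esters that give 1-alkoxycycloalkenes. The single six-membered ring is closed by intramolecular carbonyl olefination, C4 attacking C5 in a 6-exo-trig sense with respect to the C=O bond. No stereocentre is created, and C3, C6 and C2' should pass unchanged through the aprotic, amine-buffered medium. The step needs alkylidene exchange at the monosubstituted alkene to precede direct ethylidenation of the ester and needs the C1=C2 alkene to stay untouched; the ester is shielded by the C6 silyloxy group and the fully substituted C1, the trisubstituted alkene is too hindered for [2+2] addition, and its Z geometry keeps C4 and C5 within reach.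

Step 11
Reactants: 20 (3R,6S)-3-(tert-butyldimethylsilyloxy)-5-methoxy-6-(triethylsilyloxy)-1-[(2R)-2-(triethylsilyloxy)pentadecyl]cyclohexa-1,4-diene
Product: 21 (3R,6S)-3-(tert-butyldimethylsilyloxy)-1-[(2R)-2-hydroxypentadecyl]-5-methoxycyclohexa-1,4-dien-6-ol
Conditions: HF·pyridine, pyridine, THF, 0 °C
Reagents that add atoms: none
Why: Fluoride desilylation in pyridine-buffered medium exploits the much higher lability of triethylsilyl over tert-butyldimethylsilyl ethers, and the buffered non-aqueous conditions are expected to spare the enol ether and the bis-allylic positions.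

Step 12
Reactants: 21 (3R,6S)-3-(tert-butyldimethylsilyloxy)-1-[(2R)-2-hydroxypentadecyl]-5-methoxycyclohexa-1,4-dien-6-ol
Product: 22 (3R,6S)-6-acetoxy-1-[(2R)-2-acetoxypentadecyl]-3-(tert-butyldimethylsilyloxy)-5-methoxycyclohexa-1,4-diene
Conditions: Ac2O, pyridine, DMAP (cat.), CH2Cl2, 0 °C to rt
Reagents that add atoms: acetic anhydride, CC(=O)OC(C)=O
Why: DMAP-catalysed acylation of both secondary alcohols proceeds under basic conditions that the enol ether and the silyl ether tolerate.

Step 13
Reactants: 22 (3R,6S)-6-acetoxy-1-[(2R)-2-acetoxypentadecyl]-3-(tert-butyldimethylsilyloxy)-5-methoxycyclohexa-1,4-diene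
Product: 23 (3R,6S)-6-acetoxy-1-[(2R)-2-acetoxypentadecyl]-5-methoxycyclohexa-1,4-dien-3-ol (target)
Conditions: TBAF, AcOH (1:1), THF, 0 °C to rt
Reagents that add atoms: none
Why: Fluoride cleavage of the unhindered bis-allylic silyl ether under acetic acid buffering keeps the medium near neutral, so the acetates should neither migrate nor cleave and 1,4-elimination to an arene should not be triggered.

Compound list
1 | (R)-epichlorohydrin | ClC[C@H]1CO1 | starting material
2 | dodecylmagnesium bromide | CCCCCCCCCCCC[Mg]Br | starting material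
3 | (2R)-1-chloropentadecan-2-ol | CCCCCCCCCCCCC[C@@H](O)CCl | intermediate
4 | (2R)-2-tridecyloxirane | CCCCCCCCCCCCC[C@@H]1CO1 | intermediate
5 | lithium acetylide–ethylenediamine complex | [Li+].[C-]#C.NCCN | starting material
6 | (4R)-heptadec-1-yn-4-ol | CCCCCCCCCCCCC[C@H](CC#C)O | intermediate
7 | (4R)-4-(triethylsilyloxy)heptadec-1-yne | CCCCCCCCCCCCC[C@H](CC#C)O[Si](CC)(CC)CC | intermediate
8 | acrolein | C=CC=O | starting material
9 | ethyl[(4R)-4-(triethylsilyloxy)heptadec-1-yn-1-yl]zinc | CCCCCCCCCCCCC[C@H](CC#C[Zn]CC)O[Si](CC)(CC)CC | intermediate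
10 | (3S,7R)-7-(triethylsilyloxy)icos-1-en-4-yn-3-ol | CCCCCCCCCCCCC[C@H](CC#C[C@@H](O)C=C)O[Si](CC)(CC)CC | intermediate
11 | sodium cyclic vinylalanate of 10 (Al with two 2-methoxyethoxy groups bridges O3 and C5, H on C4; stereocentres as in 10) | [Na+].CCCCCCCCCCCCC[C@H](CC1=C[C@H](C=C)O[Al-]1(OCCOC)OCCOC)O[Si](CC)(CC)CC | intermediate
12 | (3S,4Z,7R)-5-iodo-7-(triethylsilyloxy)icosa-1,4-dien-3-ol | CCCCCCCCCCCCC[C@H](C/C(I)=C/[C@@H](O)C=C)O[Si](CC)(CC)CC | intermediate
13 | (3S,4Z,7R)-3-(tert-butyldimethylsilyloxy)-5-iodo-7-(triethylsilyloxy)icosa-1,4-diene | CCCCCCCCCCCCC[C@H](C/C(I)=C/[C@@H](O[Si](C)(C)C(C)(C)C)C=C)O[Si](CC)(CC)CC | intermediate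
14 | dimethyl oxalate | COC(=O)C(=O)OC | starting material
15 | alkenylmagnesium chloride from 13 (MgCl in place of iodine, geometry and stereocentres retained) | CCCCCCCCCCCCC[C@H](C/C([Mg]Cl)=C/[C@@H](O[Si](C)(C)C(C)(C)C)C=C)O[Si](CC)(CC)CC | intermediate
16 | methyl (3Z,5S)-5-(tert-butyldimethylsilyloxy)-2-oxo-3-[(2R)-2-(triethylsilyloxy)pentadecyl]hepta-3,6-dienoate | CCCCCCCCCCCCC[C@H](C/C(=C/[C@@H](O[Si](C)(C)C(C)(C)C)C=C)C(=O)C(=O)OC)O[Si](CC)(CC)CC | intermediate
17 | methyl (2S,3Z,5S)-5-(tert-butyldimethylsilyloxy)-2-hydroxy-3-[(2R)-2-(triethylsilyloxy)pentadecyl]hepta-3,6-dienoate | CCCCCCCCCCCCC[C@H](C/C(=C/[C@@H](O[Si](C)(C)C(C)(C)C)C=C)[C@H](O)C(=O)OC)O[Si](CC)(CC)CC | intermediate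
18 | methyl (2S,3Z,5S)-5-(tert-butyldimethylsilyloxy)-2-(triethylsilyloxy)-3-[(2R)-2-(triethylsilyloxy)pentadecyl]hepta-3,6-dienoate | CCCCCCCCCCCCC[C@H](C/C(=C/[C@@H](O[Si](C)(C)C(C)(C)C)C=C)[C@H](O[Si](CC)(CC)CC)C(=O)OC)O[Si](CC)(CC)CC | intermediate
19 | titanium alkylidene of 18 (terminal CH2 of the vinyl group replaced by TiCl2; stereocentres as in 18) | CCCCCCCCCCCCC[C@H](C/C(=C/[C@@H](O[Si](C)(C)C(C)(C)C)C=[Ti](Cl)Cl)[C@H](O[Si](CC)(CC)CC)C(=O)OC)O[Si](CC)(CC)CC | intermediate
20 | (3R,6S)-3-(tert-butyldimethylsilyloxy)-5-methoxy-6-(triethylsilyloxy)-1-[(2R)-2-(triethylsilyloxy)pentadecyl]cyclohexa-1,4-diene | CCCCCCCCCCCCC[C@H](CC1=C[C@@H](O[Si](C)(C)C(C)(C)C)C=C(OC)[C@H]1O[Si](CC)(CC)CC)O[Si](CC)(CC)CC | intermediate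
21 | (3R,6S)-3-(tert-butyldimethylsilyloxy)-1-[(2R)-2-hydroxypentadecyl]-5-methoxycyclohexa-1,4-dien-6-ol | CCCCCCCCCCCCC[C@H](CC1=C[C@@H](O[Si](C)(C)C(C)(C)C)C=C(OC)[C@H]1O)O | intermediate
22 | (3R,6S)-6-acetoxy-1-[(2R)-2-acetoxypentadecyl]-3-(tert-butyldimethylsilyloxy)-5-methoxycyclohexa-1,4-diene | CCCCCCCCCCCCC[C@H](CC1=C[C@@H](O[Si](C)(C)C(C)(C)C)C=C(OC)[C@H]1OC(C)=O)OC(C)=O | intermediate
23 | CNP0123936.1, (3R,6S)-6-acetoxy-1-[(2R)-2-acetoxypentadecyl]-5-methoxycyclohexa-1,4-dien-3-ol | CCCCCCCCCCCCC[C@H](CC1=C[C@@H](O)C=C(OC)[C@H]1OC(C)=O)OC(C)=O | target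

Total step count: 13. Longest linear sequence: 13 steps (1 to 23).

Steps most likely to fail

Step 10. Three processes may drain the step. The ethylidene may olefinate the ester directly before it exchanges with the vinyl group, which is slowed by the neighbouring silyloxy group. The alkylidene 19 may lose its β-silyloxy group to the oxophilic metal. Lewis-acid ionisation at a bis-allylic position may be followed by aromatisation. The fallback makes the same C4=C5 bond in two known operations. Setting out from 18, methylenation of the ester with Cp2TiMe2 (toluene, 65 °C, dark) should give (3S,4Z,6S)-6-(tert-butyldimethylsilyloxy)-2-methoxy-3-(triethylsilyloxy)-4-[(2R)-2-(triethylsilyloxy)pentadecyl]octa-1,4,7-triene F1. Enol ether–olefin ring-closing metathesis with the second-generation Grubbs catalyst RuCl2(=CHPh)(PCy3)(H2IMes) (toluene, 70 °C, argon purge) should then close the ring and return to 20.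

Step 8. Facial selectivity may be poor if the catalyst does not distinguish the ester from the branched alkenyl group as small and large substituents. The fallback replaces reagent control by separation and inversion. Setting out from 16, Luche reduction (NaBH4, CeCl3·7H2O, MeOH, −78 °C) should give 17 together with its C2 epimer, methyl (2R,3Z,5S)-5-(tert-butyldimethylsilyloxy)-2-hydroxy-3-[(2R)-2-(triethylsilyloxy)pentadecyl]hepta-3,6-dienoate F2. The two are diastereomers and are separated by chromatography. Mitsunobu esterification of the unwanted epimer (4-nitrobenzoic acid, PPh3, DIAD, toluene, 0 °C) inverts C2 to give methyl (2S,3Z,5S)-5-(tert-butyldimethylsilyloxy)-2-(4-nitrobenzoyloxy)-3-[(2R)-2-(triethylsilyloxy)pentadecyl]hepta-3,6-dienoate F3. Mild methanolysis (K2CO3, MeOH, 0 °C) then releases 17, where the route is rejoined.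

Step 4. Enantiofacial selectivity may be low, and acrolein may oligomerise under the Lewis-acidic zinc–titanium conditions. The fallback replaces asymmetric catalysis by enzymatic resolution. Setting out from 7 and 8, deprotonation of 7 (n-BuLi, THF, −78 °C) and addition to acrolein should give the C3-epimeric mixture (3RS,7R)-7-(triethylsilyloxy)icos-1-en-4-yn-3-ol F4. Lipase-catalysed transesterification (Pseudomonas cepacia lipase, vinyl acetate, hexane, rt) is expected to acylate the (3R) epimer to (3R,7R)-7-(triethylsilyloxy)icos-1-en-4-yn-3-yl acetate F5. The (3S) alcohol is left behind, is separated by chromatography and is compound 10.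

Further compounds
F1 | step 10 | (3S,4Z,6S)-6-(tert-butyldimethylsilyloxy)-2-methoxy-3-(triethylsilyloxy)-4-[(2R)-2-(triethylsilyloxy)pentadecyl]octa-1,4,7-triene | CCCCCCCCCCCCC[C@H](C/C(=C/[C@@H](O[Si](C)(C)C(C)(C)C)C=C)[C@H](O[Si](CC)(CC)CC)C(=C)OC)O[Si](CC)(CC)CC
F2 | step 8 | methyl (2R,3Z,5S)-5-(tert-butyldimethylsilyloxy)-2-hydroxy-3-[(2R)-2-(triethylsilyloxy)pentadecyl]hepta-3,6-dienoate | CCCCCCCCCCCCC[C@H](C/C(=C/[C@@H](O[Si](C)(C)C(C)(C)C)C=C)[C@@H](O)C(=O)OC)O[Si](CC)(CC)CC
F3 | step 8 | methyl (2S,3Z,5S)-5-(tert-butyldimethylsilyloxy)-2-(4-nitrobenzoyloxy)-3-[(2R)-2-(triethylsilyloxy)pentadecyl]hepta-3,6-dienoate | CCCCCCCCCCCCC[C@H](C/C(=C/[C@@H](O[Si](C)(C)C(C)(C)C)C=C)[C@H](OC(=O)c1ccc(cc1)[N+](=O)[O-])C(=O)OC)O[Si](CC)(CC)CC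
F4 | step 4 | (3RS,7R)-7-(triethylsilyloxy)icos-1-en-4-yn-3-ol (C3-epimer mixture) | CCCCCCCCCCCCC[C@H](CC#CC(O)C=C)O[Si](CC)(CC)CC
F5 | step 4 | (3R,7R)-7-(triethylsilyloxy)icos-1-en-4-yn-3-yl acetate | CCCCCCCCCCCCC[C@H](CC#C[C@H](OC(C)=O)C=C)O[Si](CC)(CC)CC
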